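**Retrosynthetic overview**
1. Moracin Q (12) ⇐ removal of three O‑isopropyl groups from 11 ⇐ O‑methylation of the 5‑OH of 10.
2. Key bond C4–CH2: photochemical radical‑pair 1,3 O→C shift of the 5‑O‑(3‑methyl‑2‑oxobutyl) ether 9, made from phenol 7 and bromoketone 8.
3. Furan ring: formal [3+2] of 2‑isopropoxy‑1,4‑benzoquinone 6 with α‑butoxystyrene 4; this sets O1, the free 5‑OH and the 6‑OiPr in one step.
4. 4 ⇐ meta C–H borylation of 1,3‑diisopropoxybenzene 1, then oxidative Heck with butyl vinyl ether 3; 6 ⇐ para‑oxidation of 2‑isopropoxyphenol 5.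
5. Ring order: both benzene rings are bought; the furan ring is the only ring formed (step 4).

Assumption: the target SMILES has no stereocentre, so no stereocontrol is needed; resorcinol and catechol are bought as their commercial O‑isopropyl‑protected forms (1 and 5).

**Step 1**
Reactants: 1, 1,3‑diisopropoxybenzene
Product: 2, 2‑(3,5‑diisopropoxyphenyl)‑4,4,5,5‑tetramethyl‑1,3,2‑dioxaborolane
Conditions: B2pin2, [Ir(OMe)(cod)]2 (1.5 mol%), dtbpy (3 mol%), THF, 80 °C
Reagents that add atoms: bis(pinacolato)diboron, CC1(C)OB(OC1(C)C)B1OC(C)(C)C(C)(C)O1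
Why: Sterically controlled Ir‑catalysed C–H borylation goes to C5, the only C–H not ortho to an alkoxy group.

**Step 2**
Reactants: 2, aryl boronate; 3, n‑butyl vinyl ether
Product: 4, 1‑(1‑butoxyvinyl)‑3,5‑diisopropoxybenzene
Conditions: 3 (5 equiv), Pd(OAc)2 (5 mol%), 2,9‑dimethyl‑1,10‑phenanthroline (6 mol%), N‑methylmorpholine, O2 (1 atm), MeCN, 50 °C; purify on Et3N‑deactivated silica
Reagents that add atoms: none (the two vinyl carbons and OBu come from 3)
Why: Oxidative Heck reaction through cationic Pd(II) with a bidentate N,N ligand arylates electron‑rich vinyl ethers at the internal carbon, giving the α‑aryl enol ether directly.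

**Step 3**
Reactants: 5, 2‑isopropoxyphenol
Product: 6, 2‑isopropoxy‑1,4‑benzoquinone
Conditions: Fremy's salt (2.2 equiv), aq. KH2PO4, acetone/H2O, 0 °C → rt
Reagents that add atoms: potassium nitrosodisulfonate, [K+].[K+].[O]N(S(=O)(=O)[O-])S(=O)(=O)[O-] (supplies the new C4 oxygen)
Why: Teuber oxidation of a phenol with a free para position gives the p‑quinone.

**Step 4**
Reactants: 6, 2‑isopropoxy‑1,4‑benzoquinone; 4, α‑butoxystyrene
Product: 7, 2‑(3,5‑diisopropoxyphenyl)‑6‑isopropoxybenzofuran‑5‑ol
Conditions: TiCl4/Ti(OiPr)4 (1:1, 1.2 equiv), CH2Cl2, −78 °C; then TsOH·H2O (cat.), rt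
Reagents that add atoms: none
Why: Lewis‑acid formal [3+2] of a 2‑alkoxyquinone with an enol ether (Engler type), in which the enol ether CH2 attacks quinone C5, the C4 oxygen closes onto the oxocarbenium and acid removes BuOH to aromatise, leaving the C1 oxygen as the free 5‑OH next to the 6‑OiPr.

**Step 5**
Reactants: 7, benzofuran‑5‑ol; 8, 1‑bromo‑3‑methylbutan‑2‑one
Product: 9, 1‑{[2‑(3,5‑diisopropoxyphenyl)‑6‑isopropoxybenzofuran‑5‑yl]oxy}‑3‑methylbutan‑2‑one
Conditions: K2CO3, acetone, 50 °C, N2
Reagents that add atoms: none (the C5 side chain comes from 8)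
Why: Williamson O‑alkylation of the only free phenol with a reactive α‑bromoketone.

**Step 6 (key step)**
Reactants: 9, aryloxy ketone
Product: 10, 1‑[2‑(3,5‑diisopropoxyphenyl)‑5‑hydroxy‑6‑isopropoxybenzofuran‑4‑yl]‑3‑methylbutan‑2‑one
Conditions: hν (300 nm, Pyrex), degassed MeCN/t‑BuOH (1:1), 3 mM, rt, to about 70% conversion; recovered 7 is recycled through step 5
Reagents that add atoms: none
Why: Proposed new method: excitation of the aryl ether chromophore homolyses the weak ArO–CH2C(=O) bond to a caged phenoxyl/α‑keto radical pair, and the only spin‑bearing carbon where recombination can re‑aromatise is C4 (C6 carries OiPr, C7a is the ring‑fusion carbon), so tautomerisation of the C4 adduct gives 10; the closest known reactions are the photo‑Claisen shift of aryl allyl and benzyl ethers, the photo‑Fries rearrangement, and the photorearrangement of aryloxyacetones to o‑hydroxybenzyl ketones.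

**Step 7**
Reactants: 10, o‑hydroxybenzyl ketone (used crude, kept away from acid)
Product: 11, 1‑[2‑(3,5‑diisopropoxyphenyl)‑6‑isopropoxy‑5‑methoxybenzofuran‑4‑yl]‑3‑methylbutan‑2‑one
Conditions: MeI, K2CO3, acetone, rt
Reagents that add atoms: iodomethane, CI
Why: Williamson methylation of the phenoxide (pKa about 10), which is far more readily formed than the ketone enolate under K2CO3, and which blocks cyclodehydration of the 5‑OH onto the side‑chain ketone.

**Step 8**
Reactants: 11, tri‑O‑isopropyl moracin Q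
Product: 12, moracin Q, 1‑[2‑(3,5‑dihydroxyphenyl)‑6‑hydroxy‑5‑methoxybenzofuran‑4‑yl]‑3‑methylbutan‑2‑one
Conditions: BCl3 (1 M in CH2Cl2, 6 equiv), CH2Cl2, −78 → 0 °C; MeOH quench
Reagents that add atoms: none
Why: Lewis‑acid dealkylation cleaves secondary (isopropyl) aryl ethers through the stabilised isopropyl cation much faster than the methyl ether, and the ketone and benzofuran tolerate BCl3 at low temperature.

**Compound list**
1 | 1,3‑diisopropoxybenzene | CC(C)Oc1cccc(OC(C)C)c1 | starting material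
2 | 2‑(3,5‑diisopropoxyphenyl)‑4,4,5,5‑tetramethyl‑1,3,2‑dioxaborolane | CC(C)Oc1cc(OC(C)C)cc(c1)B1OC(C)(C)C(C)(C)O1 | intermediate
3 | n‑butyl vinyl ether | C=COCCCC | starting material
4 | 1‑(1‑butoxyvinyl)‑3,5‑diisopropoxybenzene | C=C(OCCCC)c1cc(OC(C)C)cc(OC(C)C)c1 | intermediate
5 | 2‑isopropoxyphenol | CC(C)Oc1ccccc1O | starting material
6 | 2‑isopropoxy‑1,4‑benzoquinone | CC(C)OC1=CC(=O)C=CC1=O | intermediate
7 | 2‑(3,5‑diisopropoxyphenyl)‑6‑isopropoxybenzofuran‑5‑ol | CC(C)Oc1cc2oc(-c3cc(OC(C)C)cc(OC(C)C)c3)cc2cc1O | intermediate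
8 | 1‑bromo‑3‑methylbutan‑2‑one | CC(C)C(=O)CBr | starting material
9 | 1‑{[2‑(3,5‑diisopropoxyphenyl)‑6‑isopropoxybenzofuran‑5‑yl]oxy}‑3‑methylbutan‑2‑one | CC(C)Oc1cc2oc(-c3cc(OC(C)C)cc(OC(C)C)c3)cc2cc1OCC(=O)C(C)C | intermediate
10 | 1‑[2‑(3,5‑diisopropoxyphenyl)‑5‑hydroxy‑6‑isopropoxybenzofuran‑4‑yl]‑3‑methylbutan‑2‑one | CC(C)Oc1cc2oc(-c3cc(OC(C)C)cc(OC(C)C)c3)cc2c(CC(=O)C(C)C)c1O | intermediate
11 | 1‑[2‑(3,5‑diisopropoxyphenyl)‑6‑isopropoxy‑5‑methoxybenzofuran‑4‑yl]‑3‑methylbutan‑2‑one | CC(C)Oc1cc2oc(-c3cc(OC(C)C)cc(OC(C)C)c3)cc2c(CC(=O)C(C)C)c1OC | intermediate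
12 | moracin Q | COc1c(O)cc2oc(-c3cc(O)cc(O)c3)cc2c1CC(=O)C(C)C | target

**Totals**
Total steps: 8. Longest linear sequence: 7 (steps 1, 2, 4, 5, 6, 7, 8); step 3 is the one‑step side branch.

**Steps most likely to fail, with fallbacks**
1. Step 6 (photochemical O→C shift): expect a modest yield, with loss to out‑of‑cage phenol 7 or a poor quantum yield from the extended chromophore. Fallback: iodinate 7 at C4 (I2/morpholine, ortho to the phenol), methylate, then join the side chain by photostimulated SRN1 coupling of the aryl iodide with the potassium enolate of 3‑methylbutan‑2‑one (KOtBu, DMSO, hν).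
2. Step 4 (quinone/enol ether [3+2]): enol ether polymerisation or quinone redox side reactions are possible. Fallback: add HBr to 6 to give 5‑bromo‑2‑isopropoxyhydroquinone and build the furan by SRN1 annulation (aryl halide/enolate coupling, then cyclodehydration) with the enolate of 3,5‑diisopropoxyacetophenone, obtained by hydrolysis of 4.
3. Step 2 (oxidative Heck on a pinacol boronate, acid‑labile product): Fallback: acylative Suzuki coupling of 2 with acetic anhydride to the acetophenone, conversion to its trimethylsilyl enol ether, and Mukaiyama–Michael addition to 6 followed by acid cyclodehydration.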